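**Retrosynthetic overview**
1. The (E)-enol ester comes from a Wittig reaction of an acyloxymethylene ylide with the C10 aldehyde; that aldehyde and the acetonyl ketone both come from one ozonolysis (C10 vinyl, C5 methallyl).
2. C10 and C5 are set on the bridged enone: Cu-catalysed vinyl addition, C5 allylation, then C5 reset by deprotonation and kinetic protonation.
3. C3–OH and the C18 methylene come from epoxidation, methanolysis and ionic reduction of the enol ether in the tricyclic core.
4. The cyclohexane and pyran rings are closed together, last, by an intramolecular hetero-Diels–Alder reaction of a 2-formylcyclohepta-2,6-dienone; the seven-membered ring comes from one-carbon expansion of a cyclohexenone (ring order: six-membered carbocycle, then seven-membered ring, then cyclohexane plus pyran).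
5. The C11 quaternary stereocenter comes from ene-reductase desymmetrization of a prochiral 4,4-disubstituted cyclohexa-2,5-dienone built from a ketal nitrile and homoprenyl bromide.

Assumption: carbon labels follow vibsane numbering (C11 methyl-bearing quaternary carbon, C1 bridging CH2, C2/C14 ring-fusion CH, C3 carbinol carbon, C4 ring ketone, C5 acetonyl-bearing CH, C10 enol-ester-bearing CH, C15 CMe2, C18 OCH2); the ene-reductase of step 6 is the (S)-selective member of an Old Yellow Enzyme panel, found by screening.

**Step 1**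
Reactants: 1 ketal nitrile 1,4-dioxaspiro[4.5]decane-8-carbonitrile; 2 homoprenyl bromide 5-bromo-2-methylpent-2-ene
Product: 4 quaternary nitrile 8-(4-methylpent-3-en-1-yl)-1,4-dioxaspiro[4.5]decane-8-carbonitrile, via lithiated nitrile 3 (not isolated)
Conditions: LiN(iPr)2, THF, −78 °C; then 2, −78 °C to rt
Reagents that add atoms: none
Why: SN2 alkylation of the nitrile-stabilised carbanion builds the future C11 as a symmetric quaternary carbon, so no stereocenter is formed.

**Step 2**
Reactants: 4 quaternary nitrile
Product: 6 aldehyde 8-(4-methylpent-3-en-1-yl)-1,4-dioxaspiro[4.5]decane-8-carbaldehyde, via aldimine 5 (not isolated)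
Conditions: iBu2AlH, toluene, −78 °C; then aq. tartaric acid, 0 °C
Reagents that add atoms: water, O
Why: Partial hydride reduction of the nitrile stops at the N-aluminio imine, which hydrolyses to the non-enolisable aldehyde under acid mild enough to keep the ketal.

**Step 3**
Reactants: 6 aldehyde
Product: 8 methyl ketal 8-methyl-8-(4-methylpent-3-en-1-yl)-1,4-dioxaspiro[4.5]decane, via hydrazone 7 (not isolated)
Conditions: N2H4·H2O, KOH, diethylene glycol, 130 °C then 200 °C
Reagents that add atoms: none
Why: Wolff–Kishner reduction (Huang-Minlon procedure) turns the neopentyl CHO into the C11 methyl; ketal and trisubstituted alkene are base-stable.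

**Step 4**
Reactants: 8 methyl ketal
Product: 9 ketone 4-methyl-4-(4-methylpent-3-en-1-yl)cyclohexan-1-one
Conditions: pyridinium p-toluenesulfonate (cat.), acetone/H2O, 60 °C
Reagents that add atoms: water, O
Why: Mild acid-catalysed ketal hydrolysis (transketalisation to acetone) frees the ketone without hydrating the alkene.

**Step 5**
Reactants: 9 ketone
Product: 10 prochiral dienone 4-methyl-4-(4-methylpent-3-en-1-yl)cyclohexa-2,5-dien-1-one
Conditions: IBX (3 equiv), DMSO/fluorobenzene, 75 °C
Reagents that add atoms: none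
Why: Twofold IBX dehydrogenation of the ketone (Nicolaou oxidation) cannot aromatise because C4 is quaternary, giving the mirror-symmetric dienone with no stereocenter.

**Step 6**
Reactants: 10 prochiral dienone
Product: 11 enone (S)-4-methyl-4-(4-methylpent-3-en-1-yl)cyclohex-2-en-1-one
Conditions: ene-reductase (Old Yellow Enzyme family, (S)-selective), NAD(P)+ (cat.), HCO2Na, formate dehydrogenase, KH2PO4/K2HPO4 buffer pH 7.0, 5 vol% DMSO, 30 °C
Reagents that add atoms: none
Why: The flavin-dependent ene-reductase reduces one of the two enantiotopic C=C bonds (biocatalytic desymmetrising conjugate reduction), creating the C11 quaternary center as the first stereocenter; the isolated alkene is not a substrate.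

**Step 7**
Reactants: 11 enone
Product: 12 keto ester ethyl (5S)-5-methyl-5-(4-methylpent-3-en-1-yl)-2-oxocyclohept-3-ene-1-carboxylate
Conditions: N2CHCO2Et, BF3·OEt2, Et2O, 0 °C
Reagents that add atoms: ethyl diazoacetate, CCOC(=O)C=[N+]=[N-]
Why: Lewis-acid-promoted diazoacetate homologation (Tiffeneau–Demjanov-type 1,2-shift) in which the sp3 α'-carbon migrates in preference to the alkenyl carbon, so the new carbon (C3) enters between C=O and the saturated CH2 and C11 is untouched.

**Step 8**
Reactants: 12 keto ester
Product: 13 cycloheptenone (R)-4-methyl-4-(4-methylpent-3-en-1-yl)cyclohept-2-en-1-one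
Conditions: LiCl, DMSO/H2O, 150 °C
Reagents that add atoms: none
Why: Krapcho dealkoxycarbonylation removes the ester under neutral conditions (the CIP letter changes only because priorities change; the geometry at C11 is the same).

**Step 9**
Reactants: 13 cycloheptenone
Product: 14 hydroxymethylene ketone (4S,7Z)-7-(hydroxymethylidene)-4-methyl-4-(4-methylpent-3-en-1-yl)cyclohept-2-en-1-one
Conditions: NaH, HCO2Et, THF (cat. EtOH), 0 °C to rt; then aq. HCl
Reagents that add atoms: ethyl formate, CCOC=O
Why: Claisen formylation occurs only at C3, the sole enolisable position (no γ-hydrogen, C11 is quaternary), installing C18 at the aldehyde oxidation level.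

**Step 10**
Reactants: 14 hydroxymethylene ketone
Product: 16 tricyclic dienone enol ether, via 2-formyl dienone 15 (not isolated)
Conditions: DDQ, 1,4-dioxane, rt; then toluene, 80 °C
Reagents that add atoms: none
Why: DDQ dehydrogenation gives the 2-formyl enone, whose O=C18–C3=C2 heterodiene adds the homoprenyl alkene in an intramolecular inverse-demand hetero-Diels–Alder reaction; the tether from C11 forces the cyclohexane to bridge cis and the pyran to fuse cis, setting C2 and C14.

**Step 11**
Reactants: 16 tricyclic dienone enol ether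
Product: 18 hydroxy acetal (C3–OH, C18 methyl acetal), via alkoxy epoxide 17 (not isolated)
Conditions: DMDO, acetone/CH2Cl2, −20 to 0 °C; then MeOH, pyridinium p-toluenesulfonate (cat.), 0 °C
Reagents that add atoms: dimethyldioxirane, CC1(C)OO1; methanol, CO
Why: Electrophilic epoxidation of the enol ether C3=C18 (the enone is much less reactive) occurs on the only open face, away from the pyran ring, setting C3 with OH on the convex face; methanolysis of the alkoxy epoxide gives the stable acetal.

**Step 12**
Reactants: 18 hydroxy acetal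
Product: 19 hydroxy enone (C3–OH, C18 methylene, C4 ketone, C5=C10 enone)
Conditions: Et3SiH, BF3·OEt2, CH2Cl2, −78 to −20 °C
Reagents that add atoms: none
Why: Ionic reduction of the acetal through the C18 oxocarbenium ion (Kishi-type silane reduction) leaves the conjugated ketone and the tertiary alcohol untouched.

**Step 13**
Reactants: 19 hydroxy enone
Product: 20 triethylsilyl ether of 19
Conditions: Et3SiOTf, 2,6-lutidine, CH2Cl2, −78 to 0 °C
Reagents that add atoms: triethylsilyl trifluoromethanesulfonate, CC[Si](CC)(CC)OS(=O)(=O)C(F)(F)F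
Why: Silylation of the hindered tertiary α-ketol (the ketone has no enolisable hydrogen) blocks alkoxide chemistry in the organometallic steps.

**Step 14**
Reactants: 20 triethylsilyl ether
Product: 21 C10-vinyl trimethylsilyl enol ether
Conditions: CH2=CHMgBr, CuBr·SMe2 (20 mol %), Me3SiCl, HMPA, THF, −78 °C
Reagents that add atoms: vinylmagnesium bromide, C=C[Mg]Br; chlorotrimethylsilane, C[Si](C)(C)Cl
Why: Silyl-chloride-accelerated Cu-catalysed conjugate addition delivers vinyl to C10 from the convex face, anti to the C12–C14 bridge, setting C10 with vinyl cis to the C11 methyl; the enolate is trapped regiospecifically.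

**Step 15**
Reactants: 21 C10-vinyl trimethylsilyl enol ether
Product: 23 methallyl ketone (C5 epimer, methallyl cis to vinyl), via lithium enolate 22 (not isolated)
Conditions: MeLi, THF, 0 °C; then CH2=C(CH3)CH2Br, HMPA, −78 to 0 °C
Reagents that add atoms: 3-bromo-2-methylprop-1-ene, CC(=C)CBr
Why: The lithium enolate, regenerated regiospecifically from the silyl enol ether, is C-alkylated (SN2) by the allylic bromide mainly from the convex face, giving the C5 epimer that step 16 corrects.

**Step 16**
Reactants: 23 methallyl ketone (C5 epimer)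
Product: 25 methallyl ketone (target C5 configuration, methallyl trans to vinyl), via potassium enolate 24 (not isolated)
Conditions: KN(SiMe3)2, THF, −78 to −30 °C; then AcOH, −78 °C
Reagents that add atoms: none
Why: C5–H is the only α-hydrogen of the C4 ketone, so enolisation is regiospecific, and kinetic C-protonation from the convex face puts H-5 outside and the methallyl group on the concave face (epimerisation by deprotonation and kinetic protonation).

**Step 17**
Reactants: 25 methallyl ketone
Product: 27 keto aldehyde (C5 acetonyl, C10 CHO), via bis-ozonide 26 (not isolated)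
Conditions: O3, CH2Cl2, −78 °C; then PPh3, −78 °C to rt
Reagents that add atoms: ozone, [O-][O+]=O
Why: One ozonolysis with reductive work-up cleaves both terminal alkenes, turning methallyl into the methyl ketone and vinyl into the C10 aldehyde without touching the stereocenters.

**Step 18**
Reactants: 28 3-methylbut-2-enoyl chloride
Product: 29 chloromethyl 3-methylbut-2-enoate
Conditions: (CH2O)n, ZnCl2 (cat.), CH2Cl2, 0 °C to rt
Reagents that add atoms: paraformaldehyde (formaldehyde unit), C=O
Why: ZnCl2-catalysed insertion of formaldehyde into the acyl chloride C–Cl bond gives the chloromethyl ester; no stereocenter is involved.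

**Step 19**
Reactants: 29 chloromethyl 3-methylbut-2-enoate
Product: 30 phosphonium salt {[(3-methylbut-2-enoyl)oxy]methyl}triphenylphosphonium chloride
Conditions: PPh3, toluene, 80 °C
Reagents that add atoms: triphenylphosphine, c1ccc(cc1)P(c1ccccc1)c1ccccc1
Why: SN2 quaternisation of PPh3 by the activated chloromethyl ester gives the acyloxymethyl phosphonium salt.

**Step 20**
Reactants: 27 keto aldehyde; 30 phosphonium salt
Product: 32 silyl-protected target (E-enol ester), via phosphorus ylide 31 (not isolated)
Conditions: KN(SiMe3)2, THF, −78 °C; then 27, −78 to 0 °C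
Reagents that add atoms: none
Why: Wittig olefination with the acyloxymethylene ylide (Anders–Gaßner variant) is aldehyde-selective in the presence of both ketones and forms the enol ester directly as an E/Z mixture, from which the E isomer is separated by chromatography.

**Step 21**
Reactants: 32 silyl-protected target
Product: 33 target CNP0237201.2
Conditions: HF·pyridine, THF, 0 °C
Reagents that add atoms: none
Why: Fluoride-mediated cleavage of the tertiary triethylsilyl ether under buffered, weakly acidic conditions leaves the enol ester and both ketones intact.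

**Compound list**
1 | 1,4-dioxaspiro[4.5]decane-8-carbonitrile | N#CC1CCC2(CC1)OCCO2 | starting material
2 | 5-bromo-2-methylpent-2-ene (homoprenyl bromide) | CC(C)=CCCBr | starting material
3 | N-lithio ketenimine of 1 (lithiated nitrile, not isolated) | [Li]N=C=C1CCC2(CC1)OCCO2 | intermediate
4 | 8-(4-methylpent-3-en-1-yl)-1,4-dioxaspiro[4.5]decane-8-carbonitrile | N#CC1(CCC=C(C)C)CCC2(CC1)OCCO2 | intermediate
5 | aldimine of 6 (present as its N-aluminium adduct, not isolated) | N=CC1(CCC=C(C)C)CCC2(CC1)OCCO2 | intermediate
6 | 8-(4-methylpent-3-en-1-yl)-1,4-dioxaspiro[4.5]decane-8-carbaldehyde | O=CC1(CCC=C(C)C)CCC2(CC1)OCCO2 | intermediate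
7 | hydrazone of 6 (not isolated) | NN=CC1(CCC=C(C)C)CCC2(CC1)OCCO2 | intermediate
8 | 8-methyl-8-(4-methylpent-3-en-1-yl)-1,4-dioxaspiro[4.5]decane | CC1(CCC=C(C)C)CCC2(CC1)OCCO2 | intermediate
9 | 4-methyl-4-(4-methylpent-3-en-1-yl)cyclohexan-1-one | CC1(CCC=C(C)C)CCC(=O)CC1 | intermediate
10 | 4-methyl-4-(4-methylpent-3-en-1-yl)cyclohexa-2,5-dien-1-one (prochiral) | CC1(CCC=C(C)C)C=CC(=O)C=C1 | intermediate
11 | (S)-4-methyl-4-(4-methylpent-3-en-1-yl)cyclohex-2-en-1-one | O=C1C=C[C@@](C)(CCC=C(C)C)CC1 | intermediate
12 | ethyl (5S)-5-methyl-5-(4-methylpent-3-en-1-yl)-2-oxocyclohept-3-ene-1-carboxylate (C1 epimers, keto/enol) | O=C1C=C[C@@](C)(CCC=C(C)C)CCC1C(=O)OCC | intermediate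
13 | (R)-4-methyl-4-(4-methylpent-3-en-1-yl)cyclohept-2-en-1-one | O=C1C=C[C@@](C)(CCC=C(C)C)CCC1 | intermediate
14 | (4S,7Z)-7-(hydroxymethylidene)-4-methyl-4-(4-methylpent-3-en-1-yl)cyclohept-2-en-1-one | O/C=C1\C(=O)C=C[C@@](C)(CCC=C(C)C)CC1 | intermediate
15 | (S)-4-methyl-4-(4-methylpent-3-en-1-yl)-7-oxocyclohepta-1,5-diene-1-carbaldehyde (not isolated) | O=CC1=CC[C@](C)(CCC=C(C)C)C=CC1=O | intermediate
16 | tricyclic dienone enol ether: C2–C14 and O–C15 closed, C4 ketone, C5=C10 enone, C3=C18 enol ether; H-2, H-14 and the C11 methyl on one face of the cyclohexane, the C3–C4–C5–C10 bridge and C15 on the other | O=C1C2=COC(C)(C)[C@@H]3CC[C@@](C)(C[C@@H]32)C=C1 | intermediate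
17 | C3/C18 epoxide of 16, epoxide oxygen on the convex face (not isolated) | O=C1[C@@]24O[C@H]4OC(C)(C)[C@@H]3CC[C@@](C)(C[C@@H]32)C=C1 | intermediate
18 | C3-hydroxy C18-methoxy acetal (C18 anomers), C3–OH on the convex face | O=C1[C@]2(O)C(OC)OC(C)(C)[C@@H]3CC[C@@](C)(C[C@@H]32)C=C1 | intermediate
19 | C3-hydroxy tetrahydropyran enone (C18 methylene, C4 ketone, C5=C10 enone) | O=C1[C@]2(O)COC(C)(C)[C@@H]3CC[C@@](C)(C[C@@H]32)C=C1 | intermediate
20 | C3-O-triethylsilyl ether of 19 | O=C1[C@]2(O[Si](CC)(CC)CC)COC(C)(C)[C@@H]3CC[C@@](C)(C[C@@H]32)C=C1 | intermediate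
21 | C4 trimethylsilyl enol ether (C4=C5) with C10 vinyl on the convex face, cis to the C11 methyl | C1=C(O[Si](C)(C)C)[C@]2(O[Si](CC)(CC)CC)COC(C)(C)[C@@H]3CC[C@@](C)(C[C@@H]32)[C@H]1C=C | intermediate
22 | lithium enolate from 21 (not isolated) | C1=C(O[Li])[C@]2(O[Si](CC)(CC)CC)COC(C)(C)[C@@H]3CC[C@@](C)(C[C@@H]32)[C@H]1C=C | intermediate
23 | C5-(2-methylallyl) C10-vinyl ketone, C5 epimer (methallyl cis to vinyl) | CC(=C)C[C@H]1C(=O)[C@]2(O[Si](CC)(CC)CC)COC(C)(C)[C@@H]3CC[C@@](C)(C[C@@H]32)[C@H]1C=C | intermediate
24 | potassium enolate from 23 (not isolated) | CC(=C)CC1=C(O[K])[C@]2(O[Si](CC)(CC)CC)COC(C)(C)[C@@H]3CC[C@@](C)(C[C@@H]32)[C@H]1C=C | intermediate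
25 | C5-(2-methylallyl) C10-vinyl ketone, target C5 configuration (methallyl trans to vinyl, on the concave face) | CC(=C)C[C@@H]1C(=O)[C@]2(O[Si](CC)(CC)CC)COC(C)(C)[C@@H]3CC[C@@](C)(C[C@@H]32)[C@H]1C=C | intermediate
26 | bis-ozonide (1,2,4-trioxolanes at both former alkenes, not isolated) | CC1(C[C@@H]2C(=O)[C@]3(O[Si](CC)(CC)CC)COC(C)(C)[C@@H]4CC[C@@](C)(C[C@@H]43)[C@H]2C5OCOO5)OCOO1 | intermediate
27 | keto aldehyde: C5 acetonyl, C10 formyl, C3-O-triethylsilyl | CC(=O)C[C@@H]1C(=O)[C@]2(O[Si](CC)(CC)CC)COC(C)(C)[C@@H]3CC[C@@](C)(C[C@@H]32)[C@H]1C=O | intermediate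
28 | 3-methylbut-2-enoyl chloride | CC(C)=CC(=O)Cl | starting material
29 | chloromethyl 3-methylbut-2-enoate | CC(C)=CC(=O)OCCl | intermediate
30 | {[(3-methylbut-2-enoyl)oxy]methyl}triphenylphosphonium chloride | CC(C)=CC(=O)OC[P+](c1ccccc1)(c1ccccc1)c1ccccc1.[Cl-] | intermediate
31 | [(3-methylbut-2-enoyl)oxy]methylidene-triphenylphosphorane (not isolated) | CC(C)=CC(=O)OC=P(c1ccccc1)(c1ccccc1)c1ccccc1 | intermediate
32 | C3-O-triethylsilyl ether of the target, (E)-enol ester | CC(=O)C[C@@H]1C(=O)[C@]2(O[Si](CC)(CC)CC)COC(C)(C)[C@@H]3CC[C@@](C)(C[C@@H]32)[C@H]1/C=C/OC(=O)C=C(C)C | intermediate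
33 | CNP0237201.2: C3–OH, C10 (E)-enol senecioate and C11 methyl on the convex face; C5 acetonyl on the concave face; cis-fused gem-dimethyl tetrahydropyran | CC(=O)C[C@@H]1C(=O)[C@]2(O)COC(C)(C)[C@@H]3CC[C@@](C)(C[C@@H]32)[C@H]1/C=C/OC(=O)C=C(C)C | target

**Totals**
Total step count: 21. Longest linear sequence: 19 steps (steps 1 to 17, then 20 and 21); steps 18 and 19 are a two-step side branch.

**Three steps most likely to fail, with fallbacks**

Step 7 (ring expansion). The risk is partial migration of the alkenyl carbon or BF3-induced cyclisation of the alkene onto the activated enone. The fallback sets out from 11 and inserts the carbon by a cyclopropane route whose regiochemistry is fixed by the enolate. Kinetic α'-deprotonation and silylation (LiN(iPr)2, Me3SiCl, THF, −78 °C) give the cross-conjugated trimethylsilyl dienol ether F1. Cyclopropanation of its electron-rich enol ether double bond (Et2Zn, CH2I2, 1.1 equiv, −20 °C) gives the siloxy vinylcyclopropane F2. FeCl3 in DMF opens the ring-fusion bond (Ito–Saegusa enlargement) to the β-chloro ketone F3, and NaOAc in MeOH eliminates HCl to the cyclohepta-2,6-dienone F4. LiBH(sBu)3 at −78 °C adds hydride only to the unhindered C2 terminus (C10 is neopentyl), and the route is rejoined at 13.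

Step 16 (C5 configuration). The risk is incomplete enolisation of the hindered C5–H or protonation on the wrong face. The fallback sets out from 20 and installs the side chain before the conjugate addition, so that H-5 is the last group introduced without any deprotonation. α-Iodination (I2, pyridine, CH2Cl2) gives the α-iodo enone F5. Stille coupling with tributyl(2-methylallyl)stannane (Pd2(dba)3, AsPh3, CuI, NMP) gives the C5-methallyl enone F6. The Cu-catalysed vinyl Grignard addition of step 14 then gives the tetrasubstituted silyl enol ether F7, which is protodesilylated at −78 °C (Bu4NF buffered with AcOH) from the convex face. The route is rejoined at 25.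

Step 20 (E-enol ester). The risk is an unfavourable E/Z ratio or base-induced aldol chemistry of the keto aldehyde. The fallback sets out from 27 and builds the enol ester stereospecifically. Takai–Utimoto olefination (CrCl2, LiI, 2-(dichloromethyl)-4,4,5,5-tetramethyl-1,3,2-dioxaborolane, THF) gives the (E)-alkenyl pinacol boronate F8. KHF2 in MeOH/H2O converts it to the potassium (E)-alkenyltrifluoroborate F9. Cu-catalysed oxidative coupling with 3-methylbut-2-enoic acid (CuBr (cat.), 4-(dimethylamino)pyridine, 4 Å molecular sieves, O2, MeCN, 60 °C) forms the C–O bond with retention of alkene geometry. The route is rejoined at 32.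

**Further compounds**
F1 | step 7 | trimethylsilyl dienol ether of 11 (C1-silyloxy cyclohexa-1,5-diene) | C[Si](C)(C)OC1=CC[C@](C)(CCC=C(C)C)C=C1
F2 | step 7 | 1-(trimethylsilyloxy)bicyclo[4.1.0]hept-2-ene from F1 (cyclopropane diastereomers) | C[Si](C)(C)OC12CC1C[C@](C)(CCC=C(C)C)C=C2
F3 | step 7 | 6-chloro-4-methyl-4-(4-methylpent-3-en-1-yl)cyclohept-2-en-1-one (C6 epimers) | O=C1CC(Cl)C[C@](C)(CCC=C(C)C)C=C1
F4 | step 7 | 4-methyl-4-(4-methylpent-3-en-1-yl)cyclohepta-2,6-dien-1-one | O=C1C=CC[C@](C)(CCC=C(C)C)C=C1
F5 | step 16 | C5-iodo enone from 20 | O=C1[C@]2(O[Si](CC)(CC)CC)COC(C)(C)[C@@H]3CC[C@@](C)(C[C@@H]32)C=C1I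
F6 | step 16 | C5-(2-methylallyl) enone | O=C1[C@]2(O[Si](CC)(CC)CC)COC(C)(C)[C@@H]3CC[C@@](C)(C[C@@H]32)C=C1CC(C)=C
F7 | step 16 | C5-(2-methylallyl) C10-vinyl trimethylsilyl enol ether | CC(=C)CC1=C(O[Si](C)(C)C)[C@]2(O[Si](CC)(CC)CC)COC(C)(C)[C@@H]3CC[C@@](C)(C[C@@H]32)[C@H]1C=C
F8 | step 20 | (E)-alkenyl pinacol boronate from 27 | CC(=O)C[C@@H]1C(=O)[C@]2(O[Si](CC)(CC)CC)COC(C)(C)[C@@H]3CC[C@@](C)(C[C@@H]32)[C@H]1/C=C/B1OC(C)(C)C(C)(C)O1
F9 | step 20 | potassium (E)-alkenyltrifluoroborate | CC(=O)C[C@@H]1C(=O)[C@]2(O[Si](CC)(CC)CC)COC(C)(C)[C@@H]3CC[C@@](C)(C[C@@H]32)[C@H]1/C=C/[B-](F)(F)F.[K+]
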